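## The problem

Labels used throughout: Ca is the benzylic CH, C4 the quaternary ring carbon, C3 and C2 the ring CH2 groups, C1 the ring-fusion CH, C5=C6 the alkene, C7 the CH that carries the carbinol carbon C11, C8 and C9 the remaining CH2 groups and C10 the CH(CH3); primed numbers belong to the arene. The target joins a 3,5-diformyl-2,4,6-trihydroxyphenyl ring to a bicyclo[5.3.0]decene (five-membered ring fused to seven-membered ring, trisubstituted alkene C5=C6 starting at the fusion carbon) through Ca, which also bears an isobutyl group and is bonded to quaternary C4. The five stereocentres fall into two sets: the vicinal tertiary/quaternary pair Ca/C4 across an exocyclic bond, and the triad C1/C10/C7 on the seven-membered ring, where H-1 and H-10 are cis to each other and cis to C11 (trans to H-7). C4 can bias reactions at C5 and C1, but the trigonal C5=C6 unit separates it from C7 and C10, so the ring triad needs its own source of absolute configuration, which must then be paired correctly with Ca/C4. The Ca–C4 bond is the most congested bond in the molecule (a di-ortho-substituted aryl carbon's neighbour against a quaternary carbon); made through an open transition state, its relative configuration cannot be predicted with confidence, so cyclic control is wanted there. The groups that will not survive rough treatment are the two aldehydes on a triphenol (base, oxidants, nucleophiles), the tertiary alcohol at C11 beside allylic C7 (acid-induced ionisation and dehydration), and any carbonyl placed at C7 (enolisation into conjugation). Hence the arene is carried as its trimethyl ether without formyl groups and the carbinol is completed late. The feature that opens the key step is that C1 and C10 are adjacent sp3 carbons with cis hydrogens, C1 is flanked by C5=C6, and C7 lies between C6 and C8. One further alkene at C8=C9 makes the ring a cyclohepta-1,4-diene with C7 doubly allylic, the product pattern of a cis-1,2-dialkenylcyclopropane Cope rearrangement in which C6–C7–C8 is the three-membered ring and the cyclopentene bond C1=C5 is one of the two alkenes.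

## Retrosynthesis

**Aryl–CHO and O–CH3 bonds (23 ⇒ 22 ⇒ 20).** The two formyl groups and the three free phenols are removed first. Both are incompatible with the organometallic steps, and the two remaining aryl hydrogens of 20 each lie between two methoxy groups, the best position for directed lithiation. Electrophilic formylation under Lewis acid is ruled out by the tertiary alcohol. The forward reactions must tolerate a tertiary alkoxide and one trisubstituted alkene.

**C11–CH3 bonds and the C8/C9 hydrogens (20 ⇒ 19 ⇒ 18 ⇒ 17).** The carbinol is traced to a carboxamide at C7, and the saturated C8–C9 bond to a cis-disubstituted alkene. An sp3 tertiary carbinol at C7 would have to point one of its substituents at the reacting termini in the rearrangement (see next paragraph), whereas a planar carbonyl group can turn edge-on. An N-methoxy-N-methyl amide is chosen over a ketone or ester because its α-hydrogen, doubly allylic in 17, is the least prone to enolise. The forward steps need diimide to distinguish a disubstituted from a hindered trisubstituted alkene, and two clean methyl additions.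

**C1–C10 (17 ⇒ 16), the key cut.** Breaking C1–C10 and joining C6 to C8 gives cyclopropane 16, with the cyclopentene C1=C5 on C6 and an (E)-propenyl group on C8. This cut removes the seven-membered ring and two stereocentres at once and leaves a precursor whose stereochemistry is that of a small ring. Cuts of C8–C9 or C9–C10 (metathesis, alkylation) would leave C1, C7 and C10 to be set separately. In the boat transition state the inward hydrogens of both alkene termini lie over the cyclopropane face that carries the alkenyl groups, and they finish cis to whatever C7 carries on that face. Since 23 has H-1 and H-10 cis to C11, C11 must stand on the same face as both alkenyl groups: 16 is an all-cis 1,2,3-trisubstituted cyclopropane. The forward reaction must run below the temperature at which the C6–C8 bond homolyses.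

**C9=C10 and the all-cis arrangement (16 ⇒ 15 ⇒ 14 ⇒ 13).** The propenyl group comes from aldehyde 15 by (E)-selective, non-basic ethylidenation. 15 comes from lactone 13 by aminolysis and oxidation. The lactone is the device that makes an all-cis cyclopropane accessible: its five-membered ring forces C11 and C9 onto one face. An intermolecular cyclopropanation would put the ester trans.

**C6–C7 and C7–C8 (13 ⇒ 12 ⇒ 10).** Both bonds are cut to the (Z)-allylic diazoacetate 12, made from (Z)-dienol 10. The Z geometry places the cyclopentenyl group on the lactone face, and a chiral dirhodium carboxamidate supplies the absolute configuration of the triad. The precursor is an achiral chain on the existing cyclopentene; the forward step must override any facial bias from Ca/C4.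

**C5–C6 (10 ⇒ 9 ⇒ 7 + 8; 7 ⇒ 6).** The diene is cut at C5–C6 to enol triflate 7 and propargyl alcohol 8 (Sonogashira coupling, then cis semi-reduction of 9). An sp-carbon nucleophile is the least sensitive to the quaternary neighbour. Ketone 6 has α-hydrogens only at C1, so the triflate regiochemistry is unambiguous.

**C1–C5 (6 ⇒ 4).** Cutting the ring bond C1–C5 of cyclopentanone 6 and re-attaching C5 to an ortho oxygen of the arene gives aryl lactone 4. The forward step is an intramolecular acyl substitution by a primary alkyllithium. It puts Ca and C4 into one six-membered ring, so their relative configuration can be set by ring control instead of by an open transition state.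

**C4–C3, C4–CH3 and Ca–CH2 (4 ⇒ 3 ⇒ 2 ⇒ 1).** The quaternary centre is taken apart by two enolate alkylations of dihydrocoumarin 2 (methyl first, then the three-carbon arm trans to the isobutyl group). Ca is cut to commercial 5,7-dimethoxycoumarin 1 by catalytic asymmetric conjugate addition. A direct catalytic allylation of a 2-methylcyclopentanone enolate with an arylallyl electrophile would be shorter on paper, but it needs a di-ortho-substituted aryl allyl partner and gives no secure prediction of the Ca/C4 relationship; a chair-type Claisen analysis of the same bond gives the wrong diastereomer.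

## Roads not taken

**Alternative 1:** The arene is built last: the ring bonds C1′–C2′ and C5′–C6′ are cut, tracing the phloroglucinol to siloxyalkyne A1 at Ca and cyclobutenone A2. Heating the two would give, by a pericyclic cascade (ring opening, addition to the alkyne, ring opening, ring closure), the differentiated phloroglucinol A3.
- Merits: the congested Ca–aryl bond is never made by coupling, Ca/C4 can be set with small groups, and the oxygen pattern is fixed by the cascade. In these respects it is better than the chosen plan.
- Weak points: it is silent on the hydroazulene and the C1/C7/C10 triad, which still need a separate solution. The siloxyalkyne must be made from a neopentyl-type carboxyl next to C4. The cascade runs hot on the complete terpene, and afterwards two formylations and cleavage of an ethyl ether (as hard as a methyl ether) remain.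
- Comparison: the chosen plan buys the arene together with Ca in the first step and uses its ortho oxygen as the tether that controls C4; it spends its key step on the ring problem, which Alternative 1 leaves open.

**Alternative 2:** C1–C5 and C9–C10 are cut, with a temporary oxygen bridge between C5 and C9. Base would convert acetoxypyranone A4 into an oxidopyrylium that adds across the tethered (Z)-alkene to give the bridged enone A5.
- Merits: two rings, two C–C bonds and the cis C1/C10 relationship in one step, from a convergent precursor. In bond and ring economy it is clearly better than the chosen key step (one ring, one bond).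
- Weak points: A5 carries oxygen at C5, C6 and C9 that the target lacks. The bridge must be cleaved reductively, the C6 ketone turned into the C5=C6 alkene by a regiocontrolled elimination, and C7 created afterwards by facial reduction of the C7=C8 enone. The alkene partner is unactivated, and face selection rests on C4 through a three-atom tether.
- Comparison: the chosen rearrangement delivers the target's oxidation pattern and all three ring stereocentres directly; one hydrogenation separates 17 from the saturated ring.

**Alternative 3:** C1–C5, C2–C3 and C3–C4 are cut, with C3 coming from CO. [Rh(CO)2Cl]2 under CO would cyclise allenyne A6 through the distal allene bond to the alkylidenecyclopentenone A7.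
- Merits: three bonds and both rings in one step, the C5=C6 alkene in place, and C7 and C10 set in an open chain where they are easy to make. It is the most convergent of the four routes.
- Weak points: quaternary C4 is created in the cyclisation from a fully substituted allene terminus, so it depends on a stereodefined trisubstituted allene next to Ca. The C3 ketone must be deleted beside a quaternary carbon, and C1 is trigonal in A7 and must be reduced cis to H-10 afterwards.
- Comparison: the chosen plan fixes C4 under ring control before the key step and C1 in it, and carries no oxygen to erase; it pays with a linear sequence.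

Key step: step 13

Assumption: where a ligand or catalyst enantiomer is specified, it is the one expected by analogy with simpler substrates; its sense would be confirmed on 2 and on 13 before material is committed.

## Route

Step 1
Reactants: 1 5,7-dimethoxy-2H-chromen-2-one (5,7-dimethoxycoumarin)
Product: 2 (4R)-5,7-dimethoxy-4-(2-methylpropyl)-3,4-dihydro-2H-chromen-2-one
Conditions: i-BuMgBr (1.5 equiv), CuBr·SMe2 (5 mol %), Josiphos-type ferrocenyl diphosphine (6 mol %, enantiomer giving 4R), t-BuOMe, −72 °C; aq NH4Cl
Reagents that add atoms: isobutylmagnesium bromide, CC(C)C[Mg]Br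
Why: Copper-catalysed asymmetric conjugate addition of a Grignard reagent to a coumarin; the chiral alkylcopper–diphosphine complex selects one face of the planar lactone, so Ca is set by the catalyst.

Step 2
Reactants: 2 (4R)-4-isobutyl-5,7-dimethoxydihydrocoumarin
Product: 3 (3R,4R)-5,7-dimethoxy-3-methyl-4-(2-methylpropyl)-3,4-dihydro-2H-chromen-2-one (trans shown; the C3 epimer is equally usable)
Conditions: LiN(i-Pr)2 (1.05 equiv), THF, −78 °C; MeI, −78 → −20 °C
Reagents that add atoms: iodomethane, CI
Why: Lactone enolate alkylation; the configuration at the new centre is irrelevant because it is made trigonal again in step 3.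

Step 3
Reactants: 3 3-methyl-4-isobutyl-5,7-dimethoxydihydrocoumarin
Product: 4 (3R,4S)-3-(3-iodopropyl)-5,7-dimethoxy-3-methyl-4-(2-methylpropyl)-3,4-dihydro-2H-chromen-2-one (iodopropyl trans, methyl cis to the isobutyl group)
Conditions: LiN(i-Pr)2 (1.1 equiv), THF–DMPU, −78 °C; I(CH2)3I (4 equiv), −78 → −10 °C
Reagents that add atoms: 1,3-diiodopropane, ICCCI
Why: Second lactone enolate alkylation builds quaternary C4; the 4-isobutyl group is held pseudo-axial by the peri 5-methoxy group and shields one face, so the electrophile should enter trans to it, which is the Ca/C4 relationship of the target.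

Step 4
Reactants: 4 3-(3-iodopropyl)-3-methyl-4-isobutyl-5,7-dimethoxydihydrocoumarin
Product: 6 (2R)-2-methyl-2-[(1S)-3-methyl-1-(2,4,6-trimethoxyphenyl)butyl]cyclopentan-1-one, via lithium phenolate ketone 5 (not isolated)
Conditions: t-BuLi (2.1 equiv), Et2O–pentane, −78 °C; then MeI (5 equiv), DMPU, −78 °C → rt
Reagents that add atoms: iodomethane, CI
Why: Iodine–lithium exchange outruns attack of t-BuLi on the ester; the primary alkyllithium closes the five-membered ring on the aryl ester carbonyl (intramolecular nucleophilic acyl substitution, C1–C5), the aryloxide leaves and is O-methylated in the same flask; neither stereocentre is touched.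

Step 5
Reactants: 6 (2R)-2-methyl-2-[(1S)-1-aryl-3-methylbutyl]cyclopentanone (aryl = 2,4,6-trimethoxyphenyl)
Product: 7 5-methyl-5-[3-methyl-1-(2,4,6-trimethoxyphenyl)butyl]cyclopent-1-en-1-yl trifluoromethanesulfonate (both stereocentres as in 6)
Conditions: KN(SiMe3)2 (1.2 equiv), THF, −78 °C; PhNTf2, −78 → 0 °C
Reagents that add atoms: N-phenylbis(trifluoromethanesulfonimide), FC(F)(F)S(=O)(=O)N(c1ccccc1)S(=O)(=O)C(F)(F)F
Why: Enolate O-sulfonylation; only C1 carries α-hydrogens, so a single enol triflate (C1=C5) can form.

Step 6
Reactants: 7 enol triflate; 8 prop-2-yn-1-ol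
Product: 9 3-{5-methyl-5-[3-methyl-1-(2,4,6-trimethoxyphenyl)butyl]cyclopent-1-en-1-yl}prop-2-yn-1-ol
Conditions: PdCl2(PPh3)2 (3 mol %), CuI (6 mol %), i-Pr2NH, THF, rt
Reagents that add atoms: none
Why: Sonogashira coupling forms C5–C6; a linear copper acetylide is the nucleophile least affected by the quaternary neighbour of the triflate.

Step 7
Reactants: 9 enynol
Product: 10 (2Z)-3-{5-methyl-5-[3-methyl-1-(2,4,6-trimethoxyphenyl)butyl]cyclopent-1-en-1-yl}prop-2-en-1-ol
Conditions: Zn dust activated with Cu(OAc)2 and AgNO3, MeOH–H2O (1:1), 45 °C
Reagents that add atoms: none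
Why: Zinc(copper/silver) semi-reduction of a conjugated propargylic alkyne is cis-selective and does not over-reduce the diene, giving the Z-alkene that later places the cyclopentenyl group on the lactone face.

Step 8
Reactants: 10 (Z)-dienol
Product: 12 (2Z)-3-{5-methyl-5-[3-methyl-1-(2,4,6-trimethoxyphenyl)butyl]cyclopent-1-en-1-yl}prop-2-en-1-yl diazoacetate, via bromoacetate ester 11 (not isolated)
Conditions: BrCH2COBr, NaHCO3, MeCN, 0 °C; filter and concentrate; then TsNHNHTs, 1,8-diazabicyclo[5.4.0]undec-7-ene, THF, 0 °C
Reagents that add atoms: bromoacetyl bromide, BrCC(=O)Br; N,N′-bis(4-methylbenzenesulfonyl)hydrazine, Cc1ccc(cc1)S(=O)(=O)NNS(=O)(=O)c1ccc(C)cc1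
Why: Acylation, then N-alkylation of the bis-sulfonylhydrazine by the bromoacetate and two base-induced sulfinate eliminations give the diazoacetate under conditions that leave the diene untouched.

Step 9
Reactants: 12 (Z)-dienyl diazoacetate
Product: 13 (1S,5R,6S)-6-{5-methyl-5-[3-methyl-1-(2,4,6-trimethoxyphenyl)butyl]cyclopent-1-en-1-yl}-3-oxabicyclo[3.1.0]hexan-2-one (cyclopentenyl endo; all-cis cyclopropane C6/C7/C8)
Conditions: Rh2(5R-MEPY)4 (1 mol %; MEPY = methyl 2-oxopyrrolidine-5-carboxylate), CH2Cl2, reflux, addition of 12 over 10 h
Reagents that add atoms: none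
Why: Intramolecular cyclopropanation of a (Z)-allylic diazoacetate by a chiral dirhodium carboxamidate carbenoid; the five-membered lactone forces C11 and C9 cis, the Z-alkene places the cyclopentenyl group cis to both, and the catalyst (a class that is highly enantioselective for cis-disubstituted allylic diazoacetates) chooses the alkene face, the 5R series being the one that gives this ring-fusion sense with simple substrates.

Step 10
Reactants: 13 cyclopropane-fused lactone
Product: 14 all-cis N-methoxy-N-methyl-2-(hydroxymethyl)-3-{5-methyl-5-[3-methyl-1-(2,4,6-trimethoxyphenyl)butyl]cyclopent-1-en-1-yl}cyclopropane-1-carboxamide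
Conditions: MeNH(OMe)·HCl (3 equiv), i-PrMgCl (6 equiv), THF, −20 → 0 °C; used crude
Reagents that add atoms: N,O-dimethylhydroxylamine hydrochloride, CNOC.Cl
Why: Aminolysis of the lactone by the magnesium amide (Weinreb amide formation); the basic, weakly Lewis acidic conditions do not ionise the alkenylcyclopropane, and immediate use prevents relactonisation.

Step 11
Reactants: 14 hydroxy amide
Product: 15 all-cis 2-formyl-N-methoxy-N-methyl-3-{5-methyl-5-[3-methyl-1-(2,4,6-trimethoxyphenyl)butyl]cyclopent-1-en-1-yl}cyclopropane-1-carboxamide
Conditions: Dess–Martin periodinane (1.3 equiv), NaHCO3, CH2Cl2, 0 °C → rt; used crude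
Reagents that add atoms: none
Why: Buffered Dess–Martin oxidation of the primary alcohol; no base is present to epimerise the cis aldehyde, and the syn amide that will slow the Cope step also slows retro-Claisen opening of the cis alkenyl aldehyde at room temperature.

Step 12
Reactants: 15 cyclopropane aldehyde
Product: 16 all-cis N-methoxy-N-methyl-2-[(1E)-prop-1-en-1-yl]-3-{5-methyl-5-[3-methyl-1-(2,4,6-trimethoxyphenyl)butyl]cyclopent-1-en-1-yl}cyclopropane-1-carboxamide
Conditions: CrCl2 (8 equiv), CH3CHI2 (2 equiv), THF, 0 °C → rt; chromatography below rt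
Reagents that add atoms: 1,1-diiodoethane, CC(I)I
Why: Takai–Utimoto ethylidenation through a geminal dichromium reagent is E-selective, attacks the aldehyde and not the amide, and is non-basic, so the all-cis cyclopropane is not epimerised.

Step 13
Reactants: 16 all-cis 1-carboxamido-2-propenyl-3-cyclopentenylcyclopropane
Product: 17 C7 N-methoxy-N-methylcarboxamide of the bicyclo[5.3.0]deca-5,8-diene: C4 bearing methyl and the 1-aryl-3-methylbutyl arm as in 6, H-1 and H-10 cis to each other and cis to the C7 carboxamide, C5=C6 and C8=C9 alkenes
Conditions: toluene (0.02 M), 100 °C, sealed, trace 2,6-di-tert-butyl-4-methylphenol, base-washed glass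
Reagents that add atoms: none
Why: Concerted [3,3] sigmatropic (Cope) rearrangement through the boat transition state, the closest known reaction type being the cis-divinylcyclopropane to cyclohepta-1,4-diene rearrangement with a cycloalkene as one of the alkenes. The seven-membered ring closes by bond formation between the alkene termini C1 and C10 while the cyclopropane bond C6–C8 breaks, a strain-driven three-to-seven ring expansion that turns the cyclopentene into the fused five-membered ring. At C1 the ring carbon C2 is locked trans to C6 across C1=C5 and must point outward in the boat, so H-1 points inward over the three-membered ring; at C10 the (E)-methyl is outward for the same reason and H-10 is inward. The two inward hydrogens finish cis to each other and cis to the substituent that C7 carried on the alkenyl face, which is why the carboxamide was placed syn: C11 emerges trans to C2 and to the C10 methyl, as in 23, and C7 itself is untouched and carries the absolute configuration of step 9 into the ring. The selectivity needed is rearrangement ahead of C6–C8 homolysis (one-centre epimerisation) and of homodienyl hydrogen shift. The substrate secures it because the syn group is a planar carboxamide that can turn edge-on toward the inward hydrogens (a demand comparable to a syn methyl group), C11 has no hydrogen to transfer, and the quaternary C4 on the internal alkene carbon C5 points away from the fold. The C1–C10 bond forms on the cyclopentene face that carries the C4 methyl, anti to the bulky Ca arm, so the existing centres do not oppose the fold.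

Step 14
Reactants: 17 diene carboxamide
Product: 18 C7 N-methoxy-N-methylcarboxamide of the bicyclo[5.3.0]dec-5-ene (C8–C9 saturated; stereocentres as in 17)
Conditions: 2-nitrobenzenesulfonylhydrazide (5 equiv), Et3N, THF, rt
Reagents that add atoms: none
Why: Diimide reduction; concerted syn transfer of H2 is fast for the cis-disubstituted C8=C9 and negligible for the trisubstituted C5=C6 beside quaternary C4, and no stereocentre is created or touched.

Step 15
Reactants: 18 monoene carboxamide
Product: 19 C7 acetyl bicyclo[5.3.0]dec-5-ene (methyl ketone at C11; stereocentres as in 18)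
Conditions: MeMgBr (3 equiv), THF, −20 → 0 °C; cold aq NH4Cl
Reagents that add atoms: methylmagnesium bromide, C[Mg]Br
Why: Weinreb ketone synthesis; the chelated tetrahedral adduct survives until quench so addition stops at the ketone, and the cold neutral work-up avoids epimerisation or conjugation at C7.

Step 16
Reactants: 19 methyl ketone
Product: 20 2-[C7]-propan-2-ol of the bicyclo[5.3.0]dec-5-ene with the 2,4,6-trimethoxyphenyl arm (trimethyl ether of the target lacking both formyl groups)
Conditions: MeLi (3 equiv), CeCl3 (3.5 equiv, dried), THF, −78 °C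
Reagents that add atoms: methyllithium, [Li]C
Why: Organocerium 1,2-addition; the weakly basic methylcerium reagent adds to the enolisable β,γ-unsaturated ketone faster than it deprotonates C7, and C11 is not stereogenic.

Step 17
Reactants: 20 trimethoxyphenyl carbinol
Product: 22 2,4,6-trimethoxy-5-substituted benzene-1,3-dicarbaldehyde (trimethyl ether of the target), via monoformyl amino alkoxide 21 (not isolated)
Conditions: n-BuLi (2.3 equiv), TMEDA, THF, 0 °C; DMF (1.15 equiv), −78 → 0 °C; n-BuLi (1.6 equiv), 0 °C; DMF (4 equiv), −78 °C → rt; aq citric acid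
Reagents that add atoms: N,N-dimethylformamide, CN(C)C=O
Why: Directed ortho-lithiation and formylation, twice; each aryl hydrogen lies between two methoxy groups, the first DMF adduct persists as a lithium α-amino alkoxide that protects the aldehyde during the second lithiation, and the tertiary alcohol is masked as its alkoxide.

Step 18
Reactants: 22 dialdehyde trimethyl ether
Product: 23 target, 2,4,6-trihydroxy-5-substituted benzene-1,3-dicarbaldehyde (CNP0281883.1)
Conditions: NaSEt (12 equiv), DMF, 120 °C; aq HCl to pH 3, 0 °C
Reagents that add atoms: none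
Why: Thiolate demethylation by SN2 attack at the methyl carbons; all three aryloxide leaving groups are activated by ortho or para formyl groups, and the basic medium spares the tertiary alcohol and the alkene.

## Compound list

1 | 5,7-dimethoxy-2H-chromen-2-one | O=C1C=Cc2c(OC)cc(OC)cc2O1 | starting material
2 | (4R)-5,7-dimethoxy-4-(2-methylpropyl)-3,4-dihydro-2H-chromen-2-one | CC(C)C[C@H]1c2c(OC)cc(OC)cc2OC(=O)C1 | intermediate
3 | (3R,4R)-5,7-dimethoxy-3-methyl-4-(2-methylpropyl)-3,4-dihydro-2H-chromen-2-one (trans; C3 epimer also usable) | CC(C)C[C@H]1c2c(OC)cc(OC)cc2OC(=O)[C@@H]1C | intermediate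
4 | (3R,4S)-3-(3-iodopropyl)-5,7-dimethoxy-3-methyl-4-(2-methylpropyl)-3,4-dihydro-2H-chromen-2-one | CC(C)C[C@H]1c2c(OC)cc(OC)cc2OC(=O)[C@]1(C)CCCI | intermediate
5 | lithium 3,5-dimethoxy-2-{(1S)-3-methyl-1-[(1R)-1-methyl-2-oxocyclopentyl]butyl}phenolate | CC(C)C[C@@H](c1c([O-])cc(OC)cc1OC)[C@@]1(C)CCCC1=O.[Li+] | intermediate (not isolated)
6 | (2R)-2-methyl-2-[(1S)-3-methyl-1-(2,4,6-trimethoxyphenyl)butyl]cyclopentan-1-one | CC(C)C[C@@H](c1c(OC)cc(OC)cc1OC)[C@@]1(C)CCCC1=O | intermediate
7 | 5-methyl-5-[3-methyl-1-(2,4,6-trimethoxyphenyl)butyl]cyclopent-1-en-1-yl trifluoromethanesulfonate (stereocentres as in 6) | CC(C)C[C@@H](c1c(OC)cc(OC)cc1OC)[C@@]1(C)CCC=C1OS(=O)(=O)C(F)(F)F | intermediate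
8 | prop-2-yn-1-ol | C#CCO | starting material
9 | 3-{5-methyl-5-[3-methyl-1-(2,4,6-trimethoxyphenyl)butyl]cyclopent-1-en-1-yl}prop-2-yn-1-ol | CC(C)C[C@@H](c1c(OC)cc(OC)cc1OC)[C@@]1(C)CCC=C1C#CCO | intermediate
10 | (2Z)-3-{5-methyl-5-[3-methyl-1-(2,4,6-trimethoxyphenyl)butyl]cyclopent-1-en-1-yl}prop-2-en-1-ol | CC(C)C[C@@H](c1c(OC)cc(OC)cc1OC)[C@@]1(C)CCC=C1/C=C\CO | intermediate
11 | bromoacetate ester of 10 | CC(C)C[C@@H](c1c(OC)cc(OC)cc1OC)[C@@]1(C)CCC=C1/C=C\COC(=O)CBr | intermediate (not isolated)
12 | diazoacetate ester of 10 | CC(C)C[C@@H](c1c(OC)cc(OC)cc1OC)[C@@]1(C)CCC=C1/C=C\COC(=O)C=[N+]=[N-] | intermediate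
13 | (1S,5R,6S)-6-{5-methyl-5-[3-methyl-1-(2,4,6-trimethoxyphenyl)butyl]cyclopent-1-en-1-yl}-3-oxabicyclo[3.1.0]hexan-2-one | CC(C)C[C@@H](c1c(OC)cc(OC)cc1OC)[C@@]1(C)CCC=C1[C@@H]1[C@@H]2C(=O)OC[C@H]12 | intermediate
14 | all-cis 2-(hydroxymethyl)-N-methoxy-N-methyl-3-(cyclopentenyl)cyclopropane-1-carboxamide (cyclopentenyl unit as in 7) | CC(C)C[C@@H](c1c(OC)cc(OC)cc1OC)[C@@]1(C)CCC=C1[C@@H]1[C@H](C(=O)N(C)OC)[C@@H]1CO | intermediate
15 | all-cis 2-formyl-N-methoxy-N-methyl-3-(cyclopentenyl)cyclopropane-1-carboxamide | CC(C)C[C@@H](c1c(OC)cc(OC)cc1OC)[C@@]1(C)CCC=C1[C@@H]1[C@H](C(=O)N(C)OC)[C@@H]1C=O | intermediate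
16 | all-cis N-methoxy-N-methyl-2-[(1E)-prop-1-en-1-yl]-3-(cyclopentenyl)cyclopropane-1-carboxamide (key-step precursor) | CC(C)C[C@@H](c1c(OC)cc(OC)cc1OC)[C@@]1(C)CCC=C1[C@@H]1[C@H](C(=O)N(C)OC)[C@@H]1/C=C/C | intermediate
17 | C7 N-methoxy-N-methylcarboxamide of the bicyclo[5.3.0]deca-5,8-diene (key-step product) | CC(C)C[C@@H](c1c(OC)cc(OC)cc1OC)[C@@]1(C)CC[C@H]2C1=C[C@H](C(=O)N(C)OC)C=C[C@H]2C | intermediate
18 | C7 N-methoxy-N-methylcarboxamide of the bicyclo[5.3.0]dec-5-ene | CC(C)C[C@@H](c1c(OC)cc(OC)cc1OC)[C@@]1(C)CC[C@H]2C1=C[C@H](C(=O)N(C)OC)CC[C@H]2C | intermediate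
19 | C7 acetyl bicyclo[5.3.0]dec-5-ene | CC(C)C[C@@H](c1c(OC)cc(OC)cc1OC)[C@@]1(C)CC[C@H]2C1=C[C@H](C(C)=O)CC[C@H]2C | intermediate
20 | C7 (2-hydroxypropan-2-yl) bicyclo[5.3.0]dec-5-ene with 2,4,6-trimethoxyphenyl at Ca | CC(C)C[C@@H](c1c(OC)cc(OC)cc1OC)[C@@]1(C)CC[C@H]2C1=C[C@H](C(C)(C)O)CC[C@H]2C | intermediate
21 | dilithium salt: 3′-[(dimethylamino)(lithiooxy)methyl] derivative of the C11 lithium alkoxide of 20 | CC(C)C[C@@H](c1c(OC)c(C(O[Li])N(C)C)c(OC)cc1OC)[C@@]1(C)CC[C@H]2C1=C[C@H](C(C)(C)O[Li])CC[C@H]2C | intermediate (not isolated)
22 | 2,4,6-trimethoxy-5-substituted benzene-1,3-dicarbaldehyde (trimethyl ether of the target) | CC(C)C[C@@H](c1c(OC)c(C=O)c(OC)c(C=O)c1OC)[C@@]1(C)CC[C@H]2C1=C[C@H](C(C)(C)O)CC[C@H]2C | intermediate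
23 | CNP0281883.1, 2,4,6-trihydroxy-5-substituted benzene-1,3-dicarbaldehyde | CC(C)C[C@@H](c1c(O)c(C=O)c(O)c(C=O)c1O)[C@@]1(C)CC[C@H]2C1=C[C@H](C(C)(C)O)CC[C@H]2C | target

## Step count and risks

Total step count: 18. Longest linear sequence: 18 steps (from 1; 8 is commercial).

**Step 13 (key step).** The syn carboxamide may retard the boat transition state enough for reversible homolysis of C6–C8 to compete, which would scramble the relationship of C7 to C1 and C10; prolonged heating could also let the doubly allylic C7–H migrate. The fallback replaces the amide by a smaller formyl group. It sets out from 16 and returns at 19.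
- 16 is reduced with i-Bu2AlH at −78 °C to the all-cis cyclopropanecarbaldehyde F1.
- Heating F1 gives the C7 carbaldehyde diene F2; retro-Claisen excursions of this aldehyde to dihydrooxepines are reversible while the all-carbon rearrangement is not.
- MeMgBr at −78 °C gives the secondary alcohol F3, diimide reduces C8=C9 to give F4, and Dess–Martin oxidation gives 19.

**Step 1.** The 5- and 7-methoxy groups push electron density to C4 and the 5-methoxy group crowds it, so sluggish conjugate addition, competing attack at the lactone carbonyl and eroded enantioselectivity are possible. The fallback moves the stereo-defining event to a reduction. It does not use 1: it sets out from commercial 3,5-dimethoxyphenol and ethyl 5-methyl-3-oxohexanoate and comes back at 2.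
- Pechmann condensation (CF3CO2H) gives 5,7-dimethoxy-4-(2-methylpropyl)coumarin F5.
- Asymmetric conjugate reduction with copper hydride generated from Cu(OAc)2, DTBM-SEGPHOS and polymethylhydrosiloxane in toluene/t-BuOH gives 2.

**Step 9.** The stereocentres beside the diene may oppose the catalyst (poor facial selectivity), and the carbenoid may dimerise or add to the cyclopentene alkene. The fallback lets the chiral catalyst act on an achiral substrate and joins the pieces afterwards. It sets out from 7 and returns at 13, replacing steps 6 to 9.
- Ethyl (2Z)-3-iodoprop-2-enoate is reduced with i-Bu2AlH to (2Z)-3-iodoprop-2-en-1-ol F6.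
- F6 is converted as in step 8 into (2Z)-3-iodoprop-2-en-1-yl diazoacetate F7 and cyclised with Rh2(5R-MEPY)4 to endo-6-iodo-3-oxabicyclo[3.1.0]hexan-2-one F8.
- 7 undergoes Miyaura borylation (B2pin2, PdCl2(dppf), K2CO3) to the pinacol boronate F9.
- Suzuki–Miyaura coupling of F8 with F9 (Pd(OAc)2, PPh3, K3PO4, toluene–H2O), with retention at the cyclopropyl carbon, gives 13.

**Step 17.** The second lithiation may be incomplete, or the amino alkoxide may collapse in the flask and expose the first aldehyde to butyllithium. The fallback fixes both positions before any organolithium is used. It sets out from 20 and returns at 22.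
- N-bromosuccinimide (2 equiv, MeCN, 0 °C) brominates the two activated aryl positions to give the 3′,5′-dibromide F10.
- t-BuLi (5 equiv, THF, −78 °C) effects double bromine–lithium exchange, and DMF gives 22.

**Step 18.** Demethylation may stall once aryloxides accumulate, and thiolate may add reversibly to the aldehydes and lead to reduction products. The fallback switches from nucleophilic to chelation-assisted cleavage. It sets out from 22 and returns at 23.
- Et3SiOTf and 2,6-lutidine give the triethylsilyl ether F11.
- MgI2·OEt2 in toluene at 80 °C cleaves the three methoxy groups, each ortho to a formyl group, giving the silyl ether of the target F12.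
- Bu4NF buffered with acetic acid gives 23.

## Further compounds

F1 | step 13 | all-cis 2-[(1E)-prop-1-en-1-yl]-3-(cyclopentenyl)cyclopropane-1-carbaldehyde (formyl analogue of 16) | CC(C)C[C@@H](c1c(OC)cc(OC)cc1OC)[C@@]1(C)CCC=C1[C@@H]1[C@H](C=O)[C@@H]1/C=C/C
F2 | step 13 | C7 carbaldehyde of the bicyclo[5.3.0]deca-5,8-diene (formyl analogue of 17) | CC(C)C[C@@H](c1c(OC)cc(OC)cc1OC)[C@@]1(C)CC[C@H]2C1=C[C@H](C=O)C=C[C@H]2C
F3 | step 13 | C7 (1-hydroxyethyl) bicyclo[5.3.0]deca-5,8-diene (C11 epimers) | CC(C)C[C@@H](c1c(OC)cc(OC)cc1OC)[C@@]1(C)CC[C@H]2C1=C[C@H](C(C)O)C=C[C@H]2C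
F4 | step 13 | C7 (1-hydroxyethyl) bicyclo[5.3.0]dec-5-ene (C11 epimers) | CC(C)C[C@@H](c1c(OC)cc(OC)cc1OC)[C@@]1(C)CC[C@H]2C1=C[C@H](C(C)O)CC[C@H]2C
F5 | step 1 | 5,7-dimethoxy-4-(2-methylpropyl)-2H-chromen-2-one | CC(C)CC1=CC(=O)Oc2cc(OC)cc(OC)c12
F6 | step 9 | (2Z)-3-iodoprop-2-en-1-ol | OC/C=C\I
F7 | step 9 | (2Z)-3-iodoprop-2-en-1-yl diazoacetate | [N-]=[N+]=CC(=O)OC/C=C\I
F8 | step 9 | endo-6-iodo-3-oxabicyclo[3.1.0]hexan-2-one (ring-fusion sense as in 13) | I[C@@H]1[C@@H]2C(=O)OC[C@H]12
F9 | step 9 | pinacol boronate corresponding to triflate 7 | CC(C)C[C@@H](c1c(OC)cc(OC)cc1OC)[C@@]1(C)CCC=C1B1OC(C)(C)C(C)(C)O1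
F10 | step 17 | 3′,5′-dibromo derivative of 20 | CC(C)C[C@@H](c1c(OC)c(Br)c(OC)c(Br)c1OC)[C@@]1(C)CC[C@H]2C1=C[C@H](C(C)(C)O)CC[C@H]2C
F11 | step 18 | C11 triethylsilyl ether of 22 | CC(C)C[C@@H](c1c(OC)c(C=O)c(OC)c(C=O)c1OC)[C@@]1(C)CC[C@H]2C1=C[C@H](C(C)(C)O[Si](CC)(CC)CC)CC[C@H]2C
F12 | step 18 | C11 triethylsilyl ether of 23 | CC(C)C[C@@H](c1c(O)c(C=O)c(O)c(C=O)c1O)[C@@]1(C)CC[C@H]2C1=C[C@H](C(C)(C)O[Si](CC)(CC)CC)CC[C@H]2C
A1 | alternative 1 | triisopropylsilyl ynol ether at Ca of the complete hydroazulene (C11 triethylsilyl ether) | CC(C)C[C@@H](C#CO[Si](C(C)C)(C(C)C)C(C)C)[C@@]1(C)CC[C@H]2C1=C[C@H](C(C)(C)O[Si](CC)(CC)CC)CC[C@H]2C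
A2 | alternative 1 | 3-ethoxycyclobut-2-en-1-one | CCOC1=CC(=O)C1
A3 | alternative 1 | 2-substituted phloroglucinol with hydroxyl, ethoxy and triisopropylsiloxy groups | CC(C)C[C@@H](c1c(O)cc(OCC)cc1O[Si](C(C)C)(C(C)C)C(C)C)[C@@]1(C)CC[C@H]2C1=C[C@H](C(C)(C)O[Si](CC)(CC)CC)CC[C@H]2C
A4 | alternative 2 | 6-acetoxy-2H-pyran-3(6H)-one carrying the quaternary C4 unit with a (Z)-pent-3-enyl tether at ring position 2 and the silylated carbinol at position 4 | CC(C)C[C@@H](c1c(OC)cc(OC)cc1OC)[C@@](C)(CC/C=C\C)C1OC(OC(C)=O)C=C(C(C)(C)O[Si](C)(C)C)C1=O
A5 | alternative 2 | oxygen-bridged tricyclic enone (C6 ketone, C7=C8 alkene, C5–O–C9 bridge) | CC(C)C[C@@H](c1c(OC)cc(OC)cc1OC)[C@@]1(C)CC[C@@H]2[C@H](C)[C@H]3C=C(C(C)(C)O[Si](C)(C)C)C(=O)[C@@]12O3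
A6 | alternative 3 | allenyne with terminal alkyne at C1/C2 and trisubstituted allene C4=C5=C6 (allene configuration to be defined) | C#C[C@H](C)CC[C@@H](C(C)(C)O)C=C=C(C)[C@@H](CC(C)C)c1c(OC)cc(OC)cc1OC
A7 | alternative 3 | bicyclo[5.3.0] 4-alkylidenecyclopentenone (C3 ketone, C1=C2 and C5=C6 alkenes) | CC(C)C[C@@H](c1c(OC)cc(OC)cc1OC)[C@@]1(C)C(=O)C=C2C1=C[C@H](C(C)(C)O)CC[C@H]2C
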